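**Retrosynthetic overview**

- The strategy rests on ring A (C1–C5, C10). C3–OH, the quaternary C4 (C18 methyl, C19 hydroxymethyl) and C19–OH form a β-hydroxy ketone pattern, so the C4–C5 bond is cut by a 1,2-shift. This turns ring A into a cyclopentanol (C1, C2, C3, C5, C10) that carries a C4–C19 epoxide on C3.
- The cyclopentanol comes from 3-methylcyclopent-2-enone. Catalytic asymmetric conjugate addition of a 1-silylvinyl group sets C10. Alkylation of the trapped enolate with the bromobutenyl unit (C6, C7, C8, C17) sets C5 anti to that bulky group. Desilylation, isopropenyl addition (C3) and hydroxyl-directed epoxidation (C4) follow.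
- After the ring enlargement, C3 is reduced and the 3,19-diol is masked as an acetonide. The C10 vinyl group is extended to the C9=C11–C12 enal by cross-metathesis, and ring B is closed by 6-exo addition of the C8 vinyl radical to C9.
- The hydroxylactone (C13–C16) is taken from (S)-3-hydroxy-γ-butyrolactone and joined at C12=C13 by aldol addition and elimination; mild acid removes the protecting groups.
- Ring order: five-membered carbocycle (purchased), ring A (step 7), ring B (step 11); the lactone ring is brought in intact.

Key step: step 7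

Remark: labdane numbering is used for all intermediates; in step 1 the ligand enantiomer is the one that gives the (R)-configured quaternary carbon of 5.

**Route**

Step 1
Reactants: 1 ethynyltrimethylsilane; 2 3-methylcyclopent-2-en-1-one
Product: 5 (R)-trimethyl({3-methyl-3-[1-(trimethylsilyl)ethenyl]cyclopent-1-en-1-yl}oxy)silane, via alkenylalane 3 (not isolated), via aluminium enolate 4 (not isolated)
Conditions: 1, iBu2AlH, hexanes, 55 °C; then 2, Cu(OTf)2 (5 mol %), chiral sulfonate-bearing imidazolinium salt (NHC precursor, 5 mol %), THF, −30 °C; then TMSOTf, −78 → 0 °C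
Reagents that add atoms: trimethylsilyl trifluoromethanesulfonate, C[Si](C)(C)OS(=O)(=O)C(F)(F)F
Why: Hydroalumination places aluminium on the silicon-bearing alkyne carbon, and NHC–copper-catalysed asymmetric conjugate addition of such silyl-substituted vinylaluminium reagents to β-methyl cyclic enones is an established route to an alkenyl-bearing quaternary carbon, so C10 is set by the chiral catalyst, the silyl group makes the arm far larger than methyl (a plain alkenyl group would not steer step 3), and O-silylation of the aluminium enolate fixes the C3=C5 enolate regiochemistry.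

Step 2
Reactants: 6 3-bromobut-3-en-1-ol
Product: 7 3-bromobut-3-en-1-yl trifluoromethanesulfonate
Conditions: Tf2O, 2,6-lutidine, CH2Cl2, −78 °C; used at once
Reagents that add atoms: trifluoromethanesulfonic anhydride, O=S(=O)(OS(=O)(=O)C(F)(F)F)C(F)(F)F
Why: Standard O-triflation of a primary alcohol; the triflate is preferred to the iodide because its SN2 rate should outrun E2 loss of the allylic C7 hydrogens.

Step 3
Reactants: 5 (R)-trimethyl({3-methyl-3-[1-(trimethylsilyl)ethenyl]cyclopent-1-en-1-yl}oxy)silane; 7 3-bromobut-3-en-1-yl trifluoromethanesulfonate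
Product: 9 (2S,3R)-2-(3-bromobut-3-en-1-yl)-3-methyl-3-[1-(trimethylsilyl)ethenyl]cyclopentan-1-one, via lithium enolate 8 (not isolated)
Conditions: MeLi, THF, 0 °C; then 7, −78 → −20 °C
Reagents that add atoms: none
Why: Cleavage of the silyl enol ether by MeLi gives the C5 lithium enolate regiospecifically and SN2 enolate alkylation by the primary triflate follows, the electrophile entering C5 on the face of the small C10 methyl and opposite the bulky 1-(trimethylsilyl)ethenyl group, which sets C5 with the C6 arm trans to the C9 arm (this isomer is also the thermodynamically preferred one).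

Step 4
Reactants: 9 (2S,3R)-2-(3-bromobut-3-en-1-yl)-3-methyl-3-[1-(trimethylsilyl)ethenyl]cyclopentan-1-one
Product: 10 (2S,3S)-2-(3-bromobut-3-en-1-yl)-3-ethenyl-3-methylcyclopentan-1-one
Conditions: CF3CO2H, CH2Cl2, 0 °C, short reaction time
Reagents that add atoms: none
Why: Ipso-protodesilylation of the vinylsilane through the β-silyl-stabilised cation leaves a plain C10 vinyl group that is close to methyl in size, so that in step 5 the C5 side chain alone steers the addition; brief cold acid should not enolise the neopentylic C5.

Step 5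
Reactants: 10 (2S,3S)-2-(3-bromobut-3-en-1-yl)-3-ethenyl-3-methylcyclopentan-1-one
Product: 11 (1R,2S,3S)-2-(3-bromobut-3-en-1-yl)-3-ethenyl-3-methyl-1-(prop-1-en-2-yl)cyclopentan-1-ol
Conditions: isopropenylmagnesium bromide, CeCl3, THF, −78 °C; then H2O
Reagents that add atoms: isopropenylmagnesium bromide, C=C(C)[Mg]Br
Why: 1,2-Addition of the weakly basic organocerium reagent to the enolisable ketone; the nucleophile attacks the C3 carbonyl face opposite the adjacent C5 side chain (the two C10 groups being of similar size), giving the tertiary alcohol with OH cis to the C6 arm.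

Step 6
Reactants: 11 (1R,2S,3S)-2-(3-bromobut-3-en-1-yl)-3-ethenyl-3-methyl-1-(prop-1-en-2-yl)cyclopentan-1-ol
Product: 12 (1R,2S,3S)-2-(3-bromobut-3-en-1-yl)-3-ethenyl-3-methyl-1-[(2S)-2-methyloxiran-2-yl]cyclopentan-1-ol
Conditions: VO(acac)2 (5 mol %), t-BuOOH, CH2Cl2, 0 °C
Reagents that add atoms: tert-butyl hydroperoxide, CC(C)(C)OO
Why: Vanadium-catalysed hydroxyl-directed epoxidation acts only on the allylic isopropenyl alkene (the remote vinyl group lies trans to the hydroxyl and the bromoalkene is electron-poor); in the vanadate transition state (O–C3–C4=C19 dihedral near 50°) the ring carbon that nearly eclipses the C18 methyl should be the C2 methylene and not the branched C5, the tertiary-alcohol counterpart of the erythro preference of 2-substituted allylic alcohols, which gives the (S)-epoxide at C4.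

Step 7
Reactants: 12 (1R,2S,3S)-2-(3-bromobut-3-en-1-yl)-3-ethenyl-3-methyl-1-[(2S)-2-methyloxiran-2-yl]cyclopentan-1-ol
Product: 13 (2R,3S,4S)-3-(3-bromobut-3-en-1-yl)-4-ethenyl-2-(hydroxymethyl)-2,4-dimethylcyclohexan-1-one
Conditions: ZnBr2, CH2Cl2, −20 → 0 °C
Reagents that add atoms: none
Why: ZnBr2 binds the epoxide oxygen, the tertiary C4–O bond lengthens, and the C3–C5 bond lying anti to it shifts to C4 while the C3 oxygen becomes the carbonyl; this is a semipinacol rearrangement of a tertiary α-hydroxy epoxide, the known Lewis-acid route to β-hydroxy ketones with an α-quaternary carbon. Ring A closes by one-carbon enlargement of the five-membered ring (C1, C2, C3, C5, C10) to the six-membered ring that now contains C4, not by an end-to-end cyclisation, so the congested C4–C5 bond forms within a tight 1,2-shift and the C19 alcohol and C3 ketone are unveiled together. C4 is the only new stereocentre: it forms with inversion at the epoxide carbon, so its configuration is dictated by the epoxide configuration from step 6, while C5 migrates with retention. The step needs migratory selectivity for C5 over C2; the branched, more electron-releasing C5 should stabilise the electron-deficient transition state better than the C2 methylene, and free rotation about C3–C4 lets either bond reach the anti alignment, so aptitude and not geometry decides. Bromide capture at C4 and hydride shift from C19 are the side paths, and low temperature in a non-coordinating solvent should hold them back.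

Step 8
Reactants: 13 (2R,3S,4S)-3-(3-bromobut-3-en-1-yl)-4-ethenyl-2-(hydroxymethyl)-2,4-dimethylcyclohexan-1-one
Product: 14 (1R,2R,3S,4S)-3-(3-bromobut-3-en-1-yl)-4-ethenyl-2-(hydroxymethyl)-2,4-dimethylcyclohexan-1-ol
Conditions: NaBH4, MeOH, 0 °C
Reagents that add atoms: none
Why: Borohydride reduction of the 2,2-disubstituted cyclohexanone; hydride adds axially from the face opposite the axial C19 and C20 groups, giving the equatorial C3–OH cis to the C19 hydroxymethyl.

Step 9
Reactants: 14 (1R,2R,3S,4S)-3-(3-bromobut-3-en-1-yl)-4-ethenyl-2-(hydroxymethyl)-2,4-dimethylcyclohexan-1-ol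
Product: 15 (4aR,5S,6S,8aR)-5-(3-bromobut-3-en-1-yl)-6-ethenyl-2,2,4a,6-tetramethylhexahydro-4H-1,3-benzodioxine (the 3,19-acetonide of 14)
Conditions: 2,2-dimethoxypropane, PPTS (cat.), CH2Cl2, rt
Reagents that add atoms: 2,2-dimethoxypropane, COC(C)(C)OC
Why: Acid-catalysed transacetalisation closes the six-membered acetonide across the cis-related C3–OH and C19–OH, which protects both for the strongly basic aldol step.

Step 10
Reactants: 15 (4aR,5S,6S,8aR)-5-(3-bromobut-3-en-1-yl)-6-ethenyl-2,2,4a,6-tetramethylhexahydro-4H-1,3-benzodioxine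
Product: 16 (2E)-3-[(4aR,5S,6S,8aR)-5-(3-bromobut-3-en-1-yl)-2,2,4a,6-tetramethylhexahydro-4H-1,3-benzodioxin-6-yl]prop-2-enal
Conditions: crotonaldehyde (excess), second-generation Hoveyda–Grubbs catalyst RuCl2(SIMes)(=CH–C6H4-2-OiPr) (10 mol %), CH2Cl2, 40 °C
Reagents that add atoms: crotonaldehyde, C/C=C/C=O
Why: Olefin cross-metathesis of the neopentylic vinyl group (which cannot homodimerise) with excess crotonaldehyde should give the E-enal with loss of propene, while the 2-bromo-1,1-disubstituted alkene is too hindered and electron-poor to engage the ruthenium carbene.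

Step 11
Reactants: 16 (2E)-3-[(4aR,5S,6S,8aR)-5-(3-bromobut-3-en-1-yl)-2,2,4a,6-tetramethylhexahydro-4H-1,3-benzodioxin-6-yl]prop-2-enal
Product: 17 3,19-acetonide of 2-[(1R,4aS,5R,6R,8aS)-6-hydroxy-5-(hydroxymethyl)-5,8a-dimethyl-2-methylidenedecahydronaphthalen-1-yl]acetaldehyde
Conditions: Bu3SnH (slow addition), AIBN, benzene (0.01 M), 80 °C
Reagents that add atoms: none
Why: Tin-mediated vinyl radical cyclisation: bromine abstraction gives the C8 σ-vinyl radical, which adds 6-exo-trig to C9 (the β-carbon of the enal) through a chair transition state with the enal equatorial and eclipsing the C10–methyl bond, so that H9 ends axial and anti to C20, the exocyclic C8=C17 methylene arises directly, and the α-formyl radical is reduced by Bu3SnH.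

Step 12
Reactants: 18 (S)-3-hydroxy-γ-butyrolactone
Product: 19 (4S)-4-(triethylsilyloxy)oxolan-2-one
Conditions: Et3SiCl, imidazole, CH2Cl2, 0 °C → rt
Reagents that add atoms: chlorotriethylsilane, CC[Si](Cl)(CC)CC
Why: Routine silylation of the secondary alcohol; the triethylsilyl ether survives LiN(iPr)2 and is later removed by the same mild acid as the acetonide.

Step 13
Reactants: 19 (4S)-4-(triethylsilyloxy)oxolan-2-one; 17 ring-B aldehyde (acetonide)
Product: 21 (3,4-trans)-3-{1-hydroxy-2-[decalin unit of 17]ethyl}-4-(triethylsilyloxy)oxolan-2-one as a mixture at C12, via lithium enolate 20 (not isolated)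
Conditions: 19, LiN(iPr)2, THF, −78 °C; then 17, −78 °C; AcOH quench at −78 °C
Reagents that add atoms: none
Why: Aldol addition of the lactone lithium enolate to the aldehyde at −78 °C, where β-silyloxy lactone enolates are handled without β-elimination (as in the α-functionalisation of silylated 2-deoxyribonolactones); C14 is untouched and the new centres C12 and C13 are transient, C13 forming trans to the silyloxy group.

Step 14
Reactants: 21 aldol adduct
Product: 23 3,19-O-isopropylidene-14-O-triethylsilylandrographolide, via mesylate 22 (not isolated)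
Conditions: MsCl, Et3N, CH2Cl2, 0 °C; then DBU, rt
Reagents that add atoms: none
Why: Mesylation of the C12 alcohol and base-induced E1cB elimination; only the mesylate leaves because silyloxide is a far poorer leaving group, and the conjugated alkene is expected as the E isomer (C11 anti to the lactone carbonyl) under the equilibrating conditions.

Step 15
Reactants: 23 3,19-O-isopropylidene-14-O-triethylsilylandrographolide
Product: 24 andrographolide
Conditions: AcOH/H2O/THF (3:1:1), rt
Reagents that add atoms: none
Why: Mild aqueous acetic acid hydrolyses the triethylsilyl ether and the acetonide without ionising the allylic C14–OH or moving the exocyclic alkene, releasing the target.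

**Compound list**

1 | ethynyltrimethylsilane | C#C[Si](C)(C)C | starting material
2 | 3-methylcyclopent-2-en-1-one | CC1=CC(=O)CC1 | starting material
3 | diisobutyl[1-(trimethylsilyl)ethenyl]aluminium | C=C([Si](C)(C)C)[Al](CC(C)C)CC(C)C | intermediate (not isolated)
4 | diisobutylaluminium C3=C5 enolate of (R)-3-methyl-3-[1-(trimethylsilyl)ethenyl]cyclopentanone | CC(C)C[Al](CC(C)C)OC1=C[C@](C)(C(=C)[Si](C)(C)C)CC1 | intermediate (not isolated)
5 | (R)-trimethyl({3-methyl-3-[1-(trimethylsilyl)ethenyl]cyclopent-1-en-1-yl}oxy)silane | C[Si](C)(C)OC1=C[C@](C)(C(=C)[Si](C)(C)C)CC1 | intermediate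
6 | 3-bromobut-3-en-1-ol | C=C(Br)CCO | starting material
7 | 3-bromobut-3-en-1-yl trifluoromethanesulfonate | C=C(Br)CCOS(=O)(=O)C(F)(F)F | intermediate
8 | lithium C3=C5 enolate of (R)-3-methyl-3-[1-(trimethylsilyl)ethenyl]cyclopentanone | [Li]OC1=C[C@](C)(C(=C)[Si](C)(C)C)CC1 | intermediate (not isolated)
9 | (2S,3R)-2-(3-bromobut-3-en-1-yl)-3-methyl-3-[1-(trimethylsilyl)ethenyl]cyclopentan-1-one | C=C(Br)CC[C@@H]1C(=O)CC[C@@]1(C)C(=C)[Si](C)(C)C | intermediate
10 | (2S,3S)-2-(3-bromobut-3-en-1-yl)-3-ethenyl-3-methylcyclopentan-1-one | C=C(Br)CC[C@@H]1C(=O)CC[C@@]1(C)C=C | intermediate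
11 | (1R,2S,3S)-2-(3-bromobut-3-en-1-yl)-3-ethenyl-3-methyl-1-(prop-1-en-2-yl)cyclopentan-1-ol | C=C(Br)CC[C@@H]1[C@@](O)(C(C)=C)CC[C@@]1(C)C=C | intermediate
12 | (1R,2S,3S)-2-(3-bromobut-3-en-1-yl)-3-ethenyl-3-methyl-1-[(2S)-2-methyloxiran-2-yl]cyclopentan-1-ol | C=C(Br)CC[C@@H]1[C@@](O)([C@]2(C)CO2)CC[C@@]1(C)C=C | intermediate
13 | (2R,3S,4S)-3-(3-bromobut-3-en-1-yl)-4-ethenyl-2-(hydroxymethyl)-2,4-dimethylcyclohexan-1-one | C=C(Br)CC[C@@H]1[C@](C)(CO)C(=O)CC[C@@]1(C)C=C | intermediate
14 | (1R,2R,3S,4S)-3-(3-bromobut-3-en-1-yl)-4-ethenyl-2-(hydroxymethyl)-2,4-dimethylcyclohexan-1-ol | C=C(Br)CC[C@@H]1[C@](C)(CO)[C@H](O)CC[C@@]1(C)C=C | intermediate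
15 | (4aR,5S,6S,8aR)-5-(3-bromobut-3-en-1-yl)-6-ethenyl-2,2,4a,6-tetramethylhexahydro-4H-1,3-benzodioxine | C=C(Br)CC[C@@H]1[C@]2(C)COC(C)(C)O[C@@H]2CC[C@@]1(C)C=C | intermediate
16 | (2E)-3-[(4aR,5S,6S,8aR)-5-(3-bromobut-3-en-1-yl)-2,2,4a,6-tetramethylhexahydro-4H-1,3-benzodioxin-6-yl]prop-2-enal | C=C(Br)CC[C@@H]1[C@]2(C)COC(C)(C)O[C@@H]2CC[C@@]1(C)/C=C/C=O | intermediate
17 | 3,19-acetonide of 2-[(1R,4aS,5R,6R,8aS)-6-hydroxy-5-(hydroxymethyl)-5,8a-dimethyl-2-methylidenedecahydronaphthalen-1-yl]acetaldehyde | C=C1CC[C@@H]2[C@]3(C)COC(C)(C)O[C@@H]3CC[C@@]2(C)[C@@H]1CC=O | intermediate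
18 | (S)-3-hydroxy-γ-butyrolactone | C1C(=O)OC[C@H]1O | starting material
19 | (4S)-4-(triethylsilyloxy)oxolan-2-one | C1C(=O)OC[C@H]1O[Si](CC)(CC)CC | intermediate
20 | lithium enolate of 19 | [Li]OC1=C[C@H](O[Si](CC)(CC)CC)CO1 | intermediate (not isolated)
21 | aldol adduct of 17 and 19 (C12 carbinol as a mixture, C13 trans to the C14 silyloxy group) | C=C1CC[C@@H]2[C@]3(C)COC(C)(C)O[C@@H]3CC[C@@]2(C)[C@@H]1CC(O)[C@@H]1C(=O)OC[C@H]1O[Si](CC)(CC)CC | intermediate
22 | C12 methanesulfonate of 21 | C=C1CC[C@@H]2[C@]3(C)COC(C)(C)O[C@@H]3CC[C@@]2(C)[C@@H]1CC(OS(C)(=O)=O)[C@@H]1C(=O)OC[C@H]1O[Si](CC)(CC)CC | intermediate (not isolated)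
23 | 3,19-O-isopropylidene-14-O-triethylsilylandrographolide | C=C1CC[C@@H]2[C@]3(C)COC(C)(C)O[C@@H]3CC[C@@]2(C)[C@@H]1C/C=C1/C(=O)OC[C@H]1O[Si](CC)(CC)CC | intermediate
24 | andrographolide | C=C1CC[C@@H]2[C@](C)(CO)[C@H](O)CC[C@@]2(C)[C@@H]1C/C=C1/C(=O)OC[C@H]1O | target

**Step count**

Total: 15 steps (13 in the main line, plus step 2 and step 12 for the two side reagents).
Longest linear sequence: 13 steps (steps 1, 3–11, 13–15).

**Steps most likely to fail**

Step 7. The shift of the C2 methylene may compete with that of C5, or the tertiary C4 cation may be taken by bromide or by a hydride shift from C19 before the ring carbon moves. Fallback: setting out from 12, the tertiary hydroxyl is silylated with N-(trimethylsilyl)imidazole to give the trimethylsilyl ether of 12 F1. F1 is then rearranged with TiCl4 in CH2Cl2 at −78 °C, the known Lewis-acid rearrangement of epoxy silyl ethers. Here the silyloxy group drives the shift through an oxocarbenium ion without a zinc chelate and without free hydroxyl participation. Aqueous work-up removes the silyl group and the route is rejoined at 13.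

Step 3. C-alkylation at the neopentylic enolate carbon may be slow enough for proton transfer to the less hindered C2 enolate, O-alkylation or elimination of the triflate to take over. Fallback: setting out from 5, the C6 carbon is made electrophilic instead.
- Mannich reaction of the silyl enol ether with dimethylmethyleneammonium iodide (CH2Cl2, rt) gives the 2-[(dimethylamino)methyl] ketone F2.
- N-methylation with MeI and elimination with NaHCO3 give the α-methylene ketone F3.
- Hosomi–Sakurai conjugate addition of (2-bromoallyl)trimethylsilane with TiCl4 at −78 °C forms the C6–C7 bond.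
- Equilibration of C5 with DBU places the chain trans to the bulky silylvinyl group and rejoins the route at 9.

Step 10. Turnover at the neopentylic vinyl group may be sluggish and the ruthenium carbene may be lost through the bromoalkene. Fallback: setting out from 15, the vinyl group is cleaved by Lemieux–Johnson oxidation (OsO4 cat., NaIO4, 2,6-lutidine, dioxane–water), which should spare the electron-poor bromoalkene, to give the neopentylic C9 aldehyde F4. Wittig olefination of F4 with (triphenylphosphoranylidene)acetaldehyde in toluene at 90 °C then gives the E-enal and rejoins the route at 16.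

**Further compounds**

F1 | step 7 | trimethylsilyl ether of 12 (tertiary C3–O–SiMe3) | C=C(Br)CC[C@@H]1[C@@](O[Si](C)(C)C)([C@]2(C)CO2)CC[C@@]1(C)C=C
F2 | step 3 | 2-[(dimethylamino)methyl]-3-methyl-3-[1-(trimethylsilyl)ethenyl]cyclopentan-1-one (aminomethyl cis to the C10 methyl) | CN(C)C[C@@H]1C(=O)CC[C@@]1(C)C(=C)[Si](C)(C)C
F3 | step 3 | (R)-3-methyl-2-methylidene-3-[1-(trimethylsilyl)ethenyl]cyclopentan-1-one | C=C1C(=O)CC[C@@]1(C)C(=C)[Si](C)(C)C
F4 | step 10 | 5-(3-bromobut-3-en-1-yl)-2,2,4a,6-tetramethylhexahydro-4H-1,3-benzodioxine-6-carbaldehyde (C9 aldehyde from 15, ring configuration as in 15) | C=C(Br)CC[C@@H]1[C@]2(C)COC(C)(C)O[C@@H]2CC[C@@]1(C)C=O
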